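**Retrosynthetic overview**

- Labels used in the text: C1 = ring carbinol carbon, C4 = C(CH3)Cl, C5 = CHBr, C7 = the =CH2-bearing carbon on C1, C10 = side-chain carbinol (systematic names carry their own locants). The strategy rests on the vicinal C4–Cl/C5–Br pair of the six-membered ring, read as a former trisubstituted C4=C5 olefin. Cutting that olefin by ring-closing metathesis leaves an acyclic tertiary carbinol (allyl arm C6–C5, 3-methylbut-3-enyl arm C2–C4) whose C1 configuration comes from an allylic-alcohol epoxidation.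
- The diene diol is built by copper-catalysed carbomagnesiation of propargyl alcohol, Sharpless epoxidation and vinyl-cuprate opening; metathesis then closes the cyclohexene, the only carbocycle.
- C1 then controls C4 and C5: its hydroxyl bridges to C4 in a bromoetherification (temporary 7-oxabicyclo[2.2.1]heptane, closed in step 6), and chloride reopens the bridge at C4 with retention through the bromonium ion (step 7).
- Side chain: C7 is oxidised to the aldehyde, a C8–C12 Grignard reagent (C10 from (R)-α-hydroxy-γ-butyrolactone) is added, and oxidation, Peterson methylenation and desilylation finish the target.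

Key step: step 4

Assumption: the target SMILES is read as the (1S,3R,4R)-cyclohexanol with a (5R)-side chain, i.e. OH at C1 and Cl at C4 cis, Br at C5 trans to both (trans-Br/Cl).

**Route**

Step 1
Reactants: 1 4-bromo-2-methylbut-1-ene; 2 prop-2-yn-1-ol (propargyl alcohol)
Product: 5 5-methyl-2-methylidenehex-5-en-1-ol, via (3-methylbut-3-en-1-yl)magnesium bromide 3 (not isolated), via alkenylmagnesium alkoxide adduct 4 (not isolated)
Conditions: 1 (2.5 equiv), Mg, Et2O, reflux; then 2, CuI (10 mol%), Et2O, −10 °C → reflux; aq. NH4Cl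
Reagents that add atoms: none
Why: Copper-catalysed carbomagnesiation of the propargylic alkoxide: one equivalent of the Grignard reagent deprotonates the alcohol, the next adds anti across the alkyne with the alkyl group at the internal carbon (chelated alkenylmagnesium alkoxide), and protonolysis gives the 2-substituted allylic alcohol.

Step 2
Reactants: 5 5-methyl-2-methylidenehex-5-en-1-ol
Product: 6 [(2R)-2-(3-methylbut-3-en-1-yl)oxiran-2-yl]methanol
Conditions: Ti(OiPr)4 (10 mol%), D-(−)-diethyl tartrate (12 mol%), t-BuOOH, 4 Å molecular sieves, CH2Cl2, −20 °C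
Reagents that add atoms: tert-butyl hydroperoxide, CC(C)(C)OO
Why: Sharpless asymmetric epoxidation: the titanium–tartrate complex delivers oxygen only to the olefin of the bound allylic alkoxide, so the remote 1,1-disubstituted alkene is untouched, and D-(−)-diethyl tartrate selects the olefin face that gives the (R)-epoxide, which fixes the future C1.

Step 3
Reactants: 6 [(2R)-2-(3-methylbut-3-en-1-yl)oxiran-2-yl]methanol; 7 vinylmagnesium bromide
Product: 8 (2S)-5-methyl-2-(prop-2-en-1-yl)hex-5-ene-1,2-diol
Conditions: 7 (3.5 equiv), CuI (20 mol%), THF, −40 → 0 °C; aq. NH4Cl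
Reagents that add atoms: none
Why: Copper-catalysed Grignard opening of the 2,2-disubstituted epoxide by SN2 attack at its unsubstituted CH2; the stereocentre is not touched and the Payne rearrangement of this alkoxide is degenerate, so the configuration passes unchanged into the (S)-diol.

Step 4
Reactants: 8 (2S)-5-methyl-2-(prop-2-en-1-yl)hex-5-ene-1,2-diol
Product: 9 (1S)-1-(hydroxymethyl)-4-methylcyclohex-3-en-1-ol
Conditions: second-generation Grubbs catalyst (3 mol%), CH2Cl2 (0.02 M), 40 °C
Reagents that add atoms: none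
Why: Ring-closing olefin metathesis: the ruthenium alkylidene loads on the monosubstituted allyl terminus, adds intramolecularly [2+2] to the 1,1-disubstituted olefin, and the metallacyclobutane cycloreverts with loss of ethylene, forming the C4=C5 bond. The closest known reaction type is ring-closing metathesis of 2-substituted octa-1,7-dienes to 1-substituted cyclohexenes with second-generation ruthenium carbenes, which tolerate free hydroxyl groups. The six-membered carbocycle is closed by joining the two olefinic termini (C4 with C5), the only pairing that gives an unstrained ring. No stereocentre is formed: the ring olefin can only be cis, and C1, set in step 2, is not touched. The step needs cyclisation to outrun intermolecular metathesis, which high dilution and the gem-disubstitution at the quaternary carbinol C1 secure.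

Step 5
Reactants: 9 (1S)-1-(hydroxymethyl)-4-methylcyclohex-3-en-1-ol
Product: 10 (1S)-1-({[tert-butyl(dimethyl)silyl]oxy}methyl)-4-methylcyclohex-3-en-1-ol
Conditions: TBSCl (1.05 equiv), imidazole, CH2Cl2, 0 °C
Reagents that add atoms: tert-butyldimethylsilyl chloride, CC(C)(C)[Si](C)(C)Cl
Why: Silyl ether formation: the unhindered primary hydroxyl is silylated selectively, while the tertiary hydroxyl, needed free in the next step, does not react with TBSCl/imidazole.

Step 6
Reactants: 10 (1S)-1-({[tert-butyl(dimethyl)silyl]oxy}methyl)-4-methylcyclohex-3-en-1-ol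
Product: 11 (1R,2R,4S)-2-bromo-4-({[tert-butyl(dimethyl)silyl]oxy}methyl)-1-methyl-7-oxabicyclo[2.2.1]heptane (bromine endo)
Conditions: NBS (1.1 equiv), NaHCO3, CH2Cl2, 0 °C → rt, dark
Reagents that add atoms: N-bromosuccinimide, O=C1CCC(=O)N1Br
Why: NBS bromoetherification (intramolecular haloetherification of a cyclohex-3-en-1-ol to a 2-halo-7-oxabicyclo[2.2.1]heptane): bromonium formation is reversible and only the bromonium ion on the face opposite the C1 hydroxyl can be captured, the axial tertiary OH adding anti at the more substituted C4 through a boat, so the C1 stereocentre fixes C4 (oxygen cis to the C1 oxygen) and C5 (bromine anti, endo).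

Step 7
Reactants: 11 (1R,2R,4S)-2-bromo-4-({[tert-butyl(dimethyl)silyl]oxy}methyl)-1-methyl-7-oxabicyclo[2.2.1]heptane
Product: 12 (1S,3R,4R)-3-bromo-1-({[tert-butyl(dimethyl)silyl]oxy}methyl)-4-chloro-4-methylcyclohexan-1-ol
Conditions: TiCl4 (1.5 equiv), CH2Cl2, −78 °C; aq. NaHCO3
Reagents that add atoms: titanium tetrachloride, Cl[Ti](Cl)(Cl)Cl
Why: Proposed new method: TiCl4 binds the strained bridging ether oxygen, the C4–O bond ionises with anchimeric help from the nearly antiperiplanar endo bromine at C5 to give the bromonium ion on the face opposite the oxygen, and a chloride of the titanate, held next to C4 by the C1 alkoxide, adds to the tertiary C4 from the oxygen face, so that chlorine replaces oxygen with retention (Cl cis to the C1 hydroxyl, Br trans), while the C1–O bond, without assistance and deactivated by the β-silyloxy group, stays intact; the closest known reaction types are the hydrogen-halide and Lewis-acid cleavage of 1,4-cineole-type bridged tertiary ethers and the retentive substitution of trans-bromohydrin derivatives through bromonium ions.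

Step 8
Reactants: 12 (1S,3R,4R)-3-bromo-1-({[tert-butyl(dimethyl)silyl]oxy}methyl)-4-chloro-4-methylcyclohexan-1-ol
Product: 13 (1S,3R,4R)-3-bromo-4-chloro-1-(hydroxymethyl)-4-methylcyclohexan-1-ol
Conditions: HF·pyridine, pyridine, THF, 0 °C → rt
Reagents that add atoms: none
Why: Fluoride-mediated cleavage of the primary silyl ether in a buffered, weakly ionising medium that leaves the tertiary chloride and the secondary bromide untouched.

Step 9
Reactants: 13 (1S,3R,4R)-3-bromo-4-chloro-1-(hydroxymethyl)-4-methylcyclohexan-1-ol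
Product: 14 (1S,3R,4R)-3-bromo-4-chloro-1-hydroxy-4-methylcyclohexane-1-carbaldehyde
Conditions: (COCl)2, DMSO, CH2Cl2, −78 °C; Et3N, −78 → 0 °C; used directly
Reagents that add atoms: none
Why: Swern oxidation converts the primary alcohol into the aldehyde; the tertiary hydroxyl cannot be oxidised, activated-DMSO conditions do not cleave the glycol, and the quaternary α-carbon excludes epimerisation.

Step 10
Reactants: 15 (3R)-3-hydroxyoxolan-2-one ((R)-α-hydroxy-γ-butyrolactone)
Product: 16 (3R)-3-{[tert-butyl(dimethyl)silyl]oxy}oxolan-2-one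
Conditions: TBSCl, imidazole, DMF, rt
Reagents that add atoms: tert-butyldimethylsilyl chloride, CC(C)(C)[Si](C)(C)Cl
Why: Silyl ether formation on the secondary α-hydroxyl under mild imidazole conditions that do not epimerise the lactone α-carbon.

Step 11
Reactants: 16 (3R)-3-{[tert-butyl(dimethyl)silyl]oxy}oxolan-2-one
Product: 17 (3R)-3-{[tert-butyl(dimethyl)silyl]oxy}-2-methyloxolan-2-ol (anomer mixture in equilibrium with the open-chain hydroxy ketone)
Conditions: MeLi (1.1 equiv), THF, −78 °C; aq. NH4Cl at −78 °C
Reagents that add atoms: methyllithium, [Li]C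
Why: Mono-addition of methyllithium to the lactone: at −78 °C the tetrahedral lithium hemiketal alkoxide does not collapse, so a second addition is avoided and the C3 stereocentre is untouched.

Step 12
Reactants: 17 (3R)-3-{[tert-butyl(dimethyl)silyl]oxy}-2-methyloxolan-2-ol
Product: 18 (3R)-3-{[tert-butyl(dimethyl)silyl]oxy}-4-methylpent-4-en-1-ol
Conditions: Ph3PCH3Br, n-BuLi, THF, 0 °C → rt
Reagents that add atoms: methyltriphenylphosphonium bromide, C[P+](c1ccccc1)(c1ccccc1)c1ccccc1.[Br-]
Why: Wittig methylenation of the open-chain hydroxy ketone that is in equilibrium with the hemiketal; the lithium counter-ion and low temperature are chosen to limit epimerisation α to the ketone and silyl migration to the primary alkoxide.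

Step 13
Reactants: 18 (3R)-3-{[tert-butyl(dimethyl)silyl]oxy}-4-methylpent-4-en-1-ol
Product: 19 {[(3R)-5-bromo-2-methylpent-1-en-3-yl]oxy}(tert-butyl)dimethylsilane
Conditions: CBr4, PPh3, CH2Cl2, 0 °C
Reagents that add atoms: tetrabromomethane, BrC(Br)(Br)Br
Why: Appel reaction converts the primary alcohol into the bromide under neutral conditions that leave the allylic silyl ether and the alkene untouched.

Step 14
Reactants: 14 (1S,3R,4R)-3-bromo-4-chloro-1-hydroxy-4-methylcyclohexane-1-carbaldehyde; 19 {[(3R)-5-bromo-2-methylpent-1-en-3-yl]oxy}(tert-butyl)dimethylsilane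
Product: 21 (1S,3R,4R)-3-bromo-1-[(4R)-4-{[tert-butyl(dimethyl)silyl]oxy}-1-hydroxy-5-methylhex-5-en-1-yl]-4-chloro-4-methylcyclohexan-1-ol (both epimers at the new carbinol), via [(3R)-3-{[tert-butyl(dimethyl)silyl]oxy}-4-methylpent-4-en-1-yl]magnesium bromide 20 (not isolated)
Conditions: 19 (3 equiv), Mg, THF, 40 °C; then 14, THF, −78 °C; aq. NH4Cl
Reagents that add atoms: none
Why: Grignard formation and 1,2-addition to the aldehyde: one equivalent is spent on the tertiary hydroxyl and addition of the next to the α-alkoxy aldehyde at −78 °C is far faster than any reaction at the secondary bromide or the tertiary chloride; the new carbinol centre forms as a mixture that the next step removes.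

Step 15
Reactants: 21 (1S,3R,4R)-3-bromo-1-[(4R)-4-{[tert-butyl(dimethyl)silyl]oxy}-1-hydroxy-5-methylhex-5-en-1-yl]-4-chloro-4-methylcyclohexan-1-ol
Product: 22 (4R)-1-[(1S,3R,4R)-3-bromo-4-chloro-1-hydroxy-4-methylcyclohexyl]-4-{[tert-butyl(dimethyl)silyl]oxy}-5-methylhex-5-en-1-one
Conditions: (COCl)2, DMSO, CH2Cl2, −78 °C; Et3N, −78 → 0 °C
Reagents that add atoms: none
Why: Swern oxidation of the secondary alcohol of the glycol to the α-hydroxy ketone without C–C cleavage; the tertiary hydroxyl, the allylic silyl ether and the halides are inert.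

Step 16
Reactants: 22 (4R)-1-[(1S,3R,4R)-3-bromo-4-chloro-1-hydroxy-4-methylcyclohexyl]-4-{[tert-butyl(dimethyl)silyl]oxy}-5-methylhex-5-en-1-one
Product: 23 (1S,3R,4R)-3-bromo-1-[(5R)-5-{[tert-butyl(dimethyl)silyl]oxy}-2-hydroxy-6-methyl-1-(trimethylsilyl)hept-6-en-2-yl]-4-chloro-4-methylcyclohexan-1-ol (both epimers at the new carbinol)
Conditions: Me3SiCH2MgCl (4 equiv), CeCl3, THF, −78 → 0 °C; aq. NH4Cl
Reagents that add atoms: (trimethylsilyl)methylmagnesium chloride, C[Si](C)(C)C[Mg]Cl
Why: First stage of a Peterson olefination: the weakly basic reagent formed from Me3SiCH2MgCl and CeCl3 adds to the hindered, enolisable ketone (one equivalent is consumed by the tertiary hydroxyl) without attacking the halides, and the new carbinol centre is destroyed in the next step.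

Step 17
Reactants: 23 (1S,3R,4R)-3-bromo-1-[(5R)-5-{[tert-butyl(dimethyl)silyl]oxy}-2-hydroxy-6-methyl-1-(trimethylsilyl)hept-6-en-2-yl]-4-chloro-4-methylcyclohexan-1-ol
Product: 25 (1S,3R,4R)-3-bromo-4-chloro-1-[(5R)-5-hydroxy-6-methylhepta-1,6-dien-2-yl]-4-methylcyclohexan-1-ol, via silyl ether of the target 24 (not isolated)
Conditions: HF·pyridine, pyridine, THF, 0 °C → rt
Reagents that add atoms: none
Why: Acid-promoted Peterson elimination of the tertiary β-hydroxysilane gives the 1,1-disubstituted C7 methylene, and the same buffered HF·pyridine then cleaves the secondary silyl ether; no stereocentre is touched.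

**Compound list**

1 | 4-bromo-2-methylbut-1-ene | C=C(C)CCBr | starting material
2 | prop-2-yn-1-ol | C#CCO | starting material
3 | (3-methylbut-3-en-1-yl)magnesium bromide | C=C(C)CC[Mg]Br | intermediate
4 | bromomagnesium (2Z)-3-(bromomagnesio)-2-(3-methylbut-3-en-1-yl)prop-2-en-1-olate | Br[Mg]/C=C(\CO[Mg]Br)CCC(C)=C | intermediate
5 | 5-methyl-2-methylidenehex-5-en-1-ol | C=C(C)CCC(=C)CO | intermediate
6 | [(2R)-2-(3-methylbut-3-en-1-yl)oxiran-2-yl]methanol | OC[C@]1(CCC(C)=C)CO1 | intermediate
7 | vinylmagnesium bromide | C=C[Mg]Br | starting material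
8 | (2S)-5-methyl-2-(prop-2-en-1-yl)hex-5-ene-1,2-diol | C=CC[C@](O)(CO)CCC(C)=C | intermediate
9 | (1S)-1-(hydroxymethyl)-4-methylcyclohex-3-en-1-ol | OC[C@]1(O)CCC(C)=CC1 | intermediate
10 | (1S)-1-({[tert-butyl(dimethyl)silyl]oxy}methyl)-4-methylcyclohex-3-en-1-ol | CC(C)(C)[Si](C)(C)OC[C@]1(O)CCC(C)=CC1 | intermediate
11 | (1R,2R,4S)-2-bromo-4-({[tert-butyl(dimethyl)silyl]oxy}methyl)-1-methyl-7-oxabicyclo[2.2.1]heptane | CC(C)(C)[Si](C)(C)OC[C@]1(O2)CC[C@]2(C)[C@H](Br)C1 | intermediate
12 | (1S,3R,4R)-3-bromo-1-({[tert-butyl(dimethyl)silyl]oxy}methyl)-4-chloro-4-methylcyclohexan-1-ol | CC(C)(C)[Si](C)(C)OC[C@]1(O)CC[C@@](C)(Cl)[C@H](Br)C1 | intermediate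
13 | (1S,3R,4R)-3-bromo-4-chloro-1-(hydroxymethyl)-4-methylcyclohexan-1-ol | OC[C@]1(O)CC[C@@](C)(Cl)[C@H](Br)C1 | intermediate
14 | (1S,3R,4R)-3-bromo-4-chloro-1-hydroxy-4-methylcyclohexane-1-carbaldehyde | O=C[C@]1(O)CC[C@@](C)(Cl)[C@H](Br)C1 | intermediate
15 | (3R)-3-hydroxyoxolan-2-one | O[C@@H]1CCOC1=O | starting material
16 | (3R)-3-{[tert-butyl(dimethyl)silyl]oxy}oxolan-2-one | CC(C)(C)[Si](C)(C)O[C@@H]1CCOC1=O | intermediate
17 | (3R)-3-{[tert-butyl(dimethyl)silyl]oxy}-2-methyloxolan-2-ol (anomer mixture) | CC1(O)OCC[C@H]1O[Si](C)(C)C(C)(C)C | intermediate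
18 | (3R)-3-{[tert-butyl(dimethyl)silyl]oxy}-4-methylpent-4-en-1-ol | C=C(C)[C@H](O[Si](C)(C)C(C)(C)C)CCO | intermediate
19 | {[(3R)-5-bromo-2-methylpent-1-en-3-yl]oxy}(tert-butyl)dimethylsilane | C=C(C)[C@H](O[Si](C)(C)C(C)(C)C)CCBr | intermediate
20 | [(3R)-3-{[tert-butyl(dimethyl)silyl]oxy}-4-methylpent-4-en-1-yl]magnesium bromide | C=C(C)[C@H](O[Si](C)(C)C(C)(C)C)CC[Mg]Br | intermediate
21 | (1S,3R,4R)-3-bromo-1-[(4R)-4-{[tert-butyl(dimethyl)silyl]oxy}-1-hydroxy-5-methylhex-5-en-1-yl]-4-chloro-4-methylcyclohexan-1-ol (epimers at C1 of the side chain) | C=C(C)[C@H](O[Si](C)(C)C(C)(C)C)CCC(O)[C@]1(O)CC[C@@](C)(Cl)[C@H](Br)C1 | intermediate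
22 | (4R)-1-[(1S,3R,4R)-3-bromo-4-chloro-1-hydroxy-4-methylcyclohexyl]-4-{[tert-butyl(dimethyl)silyl]oxy}-5-methylhex-5-en-1-one | C=C(C)[C@H](O[Si](C)(C)C(C)(C)C)CCC(=O)[C@]1(O)CC[C@@](C)(Cl)[C@H](Br)C1 | intermediate
23 | (1S,3R,4R)-3-bromo-1-[(5R)-5-{[tert-butyl(dimethyl)silyl]oxy}-2-hydroxy-6-methyl-1-(trimethylsilyl)hept-6-en-2-yl]-4-chloro-4-methylcyclohexan-1-ol (epimers at C2 of the side chain) | C=C(C)[C@H](O[Si](C)(C)C(C)(C)C)CCC(O)(C[Si](C)(C)C)[C@]1(O)CC[C@@](C)(Cl)[C@H](Br)C1 | intermediate
24 | (1S,3R,4R)-3-bromo-1-[(5R)-5-{[tert-butyl(dimethyl)silyl]oxy}-6-methylhepta-1,6-dien-2-yl]-4-chloro-4-methylcyclohexan-1-ol | C=C(C)[C@H](O[Si](C)(C)C(C)(C)C)CCC(=C)[C@]1(O)CC[C@@](C)(Cl)[C@H](Br)C1 | intermediate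
25 | (1S,3R,4R)-3-bromo-4-chloro-1-[(5R)-5-hydroxy-6-methylhepta-1,6-dien-2-yl]-4-methylcyclohexan-1-ol | C=C(C)[C@H](O)CCC(=C)[C@]1(O)CC[C@@](C)(Cl)[C@H](Br)C1 | target

**Step count**

Total: 17 steps. Longest linear sequence: 13 steps (steps 1–9 and 14–17); the side-chain bromide 19 takes 4 steps (steps 10–13).

**Steps most likely to fail**

Step 7 (chloride opening of the bromo ether). The ring opening may ionise the wrong C–O bond, lose a proton from the bromonium ion to give an allylic bromide, or close back to the ether on work-up. The fallback sets out from 11 and replaces the Lewis-acid chlorinolysis by the classical acylative cleavage of ethers. Acetyl chloride with catalytic ZnCl2 in CH2Cl2 at 0 °C acylates the bridging oxygen, the bromine-assisted C4–O ionisation follows, and chloride adds at C4. This should give (1S,3R,4R)-3-bromo-1-({[tert-butyl(dimethyl)silyl]oxy}methyl)-4-chloro-4-methylcyclohexyl acetate F1, in which the C1 oxygen is held as an ester and cannot re-close. Reduction with iBu2AlH in CH2Cl2 at −78 °C removes the tertiary acetate, and the route is rejoined at 12.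

Step 6 (bromoetherification). Capture of the bromonium ion by outside nucleophiles, or allylic bromination, may outrun the strained boat-like bridging by the tertiary hydroxyl. The fallback sets out from 10 and forms the C4–O and C5–Br bonds in separate operations. Intramolecular oxymercuration with Hg(OAc)2 in THF is reversible, so the bridged Markovnikov adduct with mercury anti to the new C–O bond should accumulate. Exchange with aqueous KBr gives bromo[(1R,2R,4S)-4-({[tert-butyl(dimethyl)silyl]oxy}methyl)-1-methyl-7-oxabicyclo[2.2.1]heptan-2-yl]mercury F2. Brominolysis with Br2 in pyridine, which replaces mercury by bromine with retention, returns the route at 11.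

Step 14 (Grignard addition to the hydroxy aldehyde). The organomagnesium reagent may be lost to dehydrohalogenation or halogen–metal exchange at the vicinal dihalide, or the free α-hydroxy aldehyde may self-condense before addition. The fallback sets out from 14 and 18 and makes the C7–C8 bond by acyl cross-coupling (Fukuyama coupling) in place of carbonyl addition. Pinnick oxidation of 14 (NaClO2, NaH2PO4, 2-methylbut-2-ene, t-BuOH/H2O) gives (1S,3R,4R)-3-bromo-4-chloro-1-hydroxy-4-methylcyclohexane-1-carboxylic acid F3. Thioesterification with ethanethiol, dicyclohexylcarbodiimide and catalytic 4-(dimethylamino)pyridine gives S-ethyl (1S,3R,4R)-3-bromo-4-chloro-1-hydroxy-4-methylcyclohexane-1-carbothioate F4. In parallel, alcohol 18 is converted with I2, PPh3 and imidazole into tert-butyl{[(3R)-5-iodo-2-methylpent-1-en-3-yl]oxy}dimethylsilane F5. Zinc insertion (activated Zn, THF, supernatant used) gives [(3R)-3-{[tert-butyl(dimethyl)silyl]oxy}-4-methylpent-4-en-1-yl]zinc iodide F6. Coupling of F4 with F6 under PdCl2(PPh3)2 catalysis in toluene at rt gives the ketone directly, and the route is rejoined at 22 without step 15.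

Further compounds
F1 | step 7 | (1S,3R,4R)-3-bromo-1-({[tert-butyl(dimethyl)silyl]oxy}methyl)-4-chloro-4-methylcyclohexyl acetate | CC(=O)O[C@@]1(CO[Si](C)(C)C(C)(C)C)CC[C@@](C)(Cl)[C@H](Br)C1
F2 | step 6 | bromo[(1R,2R,4S)-4-({[tert-butyl(dimethyl)silyl]oxy}methyl)-1-methyl-7-oxabicyclo[2.2.1]heptan-2-yl]mercury | CC(C)(C)[Si](C)(C)OC[C@]1(O2)CC[C@]2(C)[C@H]([Hg]Br)C1
F3 | step 14 | (1S,3R,4R)-3-bromo-4-chloro-1-hydroxy-4-methylcyclohexane-1-carboxylic acid | OC(=O)[C@]1(O)CC[C@@](C)(Cl)[C@H](Br)C1
F4 | step 14 | S-ethyl (1S,3R,4R)-3-bromo-4-chloro-1-hydroxy-4-methylcyclohexane-1-carbothioate | CCSC(=O)[C@]1(O)CC[C@@](C)(Cl)[C@H](Br)C1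
F5 | step 14 | tert-butyl{[(3R)-5-iodo-2-methylpent-1-en-3-yl]oxy}dimethylsilane | C=C(C)[C@H](O[Si](C)(C)C(C)(C)C)CCI
F6 | step 14 | [(3R)-3-{[tert-butyl(dimethyl)silyl]oxy}-4-methylpent-4-en-1-yl]zinc iodide | C=C(C)[C@H](O[Si](C)(C)C(C)(C)C)CC[Zn]I
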